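**Reading time.** The four flasks are read at 4.0 h, with E charged one to one against L. I work with the fraction of L left, f, and its reciprocal r, and not with the G made.

| setting | north-west | east | violet | red | amber | teal |
|---|---|---|---|---|---|---|
| L | 0.037 M | 0.31 M | 0.025 M | 0.050 M | 0.10 M | 0.20 M |
| E | 1 equiv | 1 equiv | 1.00 equiv | 1.00 equiv | 1.00 equiv | 1.00 equiv |
| remark | run made earlier | run made earlier |  |  |  |  |
| time |  |  | 4.0 h | 4.0 h | 4.0 h | 4.0 h |

| run | time / min | G / % | L / % |
|---|---|---|---|
| north-west | 15.0 | 3.5 | 85.2 |
| north-west | 30.0 | 5.1 | 74.6 |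
| north-west | 50.0 | 6.1 | 64.7 |
| north-west | 60.0 | 6.2 | 60.7 |
| north-west | 80.0 | 6.6 | 54.8 |
| north-west | 90.0 | 6.5 | 52.3 |
| north-west | 120 | 6.0 | 46.3 |
| east | 6.00 | 13.7 | 80.9 |
| east | 20.0 | 25.1 | 54.1 |
| east | 30.0 | 25.9 | 42.8 |
| east | 50.0 | 22.1 | 29.9 |
| east | 80.0 | 17.2 | 21.1 |
| east | 90.0 | 15.9 | 19.2 |
| east | 120 | 12.9 | 15.5 |

(scatter of a reading: 0.3 percentage points)

- candidate steps: L + E <-> G + Q; G <-> J; L <-> D
- "hardly changes" means that all values lie within two and a half points (for a concentration: within two and a half percent of the largest)

- [G] at the end for violet, red, amber, teal, in this order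
- how that number moves from the first to the last of them (falls, then rises / rises all the way / rises, then falls / hardly changes / falls all the way)

**Concentration.** By hand, a second-order step of L with E makes r climb in a straight line with c·t, where c is the L charged and t the time. I take the first-order loss of L into D to add a term a that does not depend on c. The two runs read at 120 min give 0.131 M⁻¹ min⁻¹ for the reciprocal slope B, the rise of r per unit of c·t between two flasks read at one time, and a = 1.58. The same pair read at 90.0 min gives 0.134 M⁻¹ min⁻¹, so I carry B.

**Time.** By hand, doubling t moves c·t as doubling c does. Holding a at its last value, which is my judgement, I reckon L left at 4.0 h as 42.3% in violet and 12.7% in teal. Late on I take E left as a·f, which treats a as L and D together over L, so I reckon the conversion of E at 33.2% in violet and 79.9% in teal. Reckoned the same way at 120 min, G as a share of the E reacted comes to 22.3% in the north-west run and 17.1% in the east run. Borrowing these for violet and teal at 4.0 h, again my judgement, I reckon [G] at 0.00185 M and 0.0273 M, a rise larger than the fall of the share.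

**The forecast.** It gives 0.0012 M, 0.0035 M, 0.0089 M and 0.02 M, a row that rises all the way: “The concentration rises throughout.” My two ends stand above its ends.

**In the flask.** The flasks give 0.00136 M, 0.00391 M, 0.00988 M and 0.0225 M, and the row rises all the way, below my two ends.

    L + E ⇌ G + Q (K = 30.0, k = 0.100 M⁻¹ min⁻¹)
    G ⇌ J (K = 6.80, k = 0.0350 min⁻¹)
    L ⇌ D (K = 0.630, k = 0.00760 min⁻¹)

**Read back.** In violet the relaxation half-life of G and J, 0.288 h, is shorter than the 4.0 h of reading, and at that time violet holds G at 5.44% beside J at 23.5%. The reciprocal slope 0.131 M⁻¹ min⁻¹ put L left in teal at 12.7%, and teal stands at 14.0%; red at 2.00 h and violet at 4.00 h share one c·t and stand at 42.5% and 42.3%.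

The readings come from a simulation for an exercise.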